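A direct plan would join the 2-borylated tryptamine carbamate A1 and 5-benzyloxy-4-bromo-7-methoxyindole A2 by Suzuki coupling and unmask the N-methylamine and the phenol to reach amino phenol A3. It would then close the piperidine and dihydrofuran rings of A3 in one formaldehyde cascade under a chiral phosphoric acid (Mannich spirocyclisation to spiroindolenine A4, 1,2-shift, capture by the phenol), before a last Mannich reaction.
- The Suzuki union of A1 and A2 would be weak: boronate A1 protodeboronates readily and would have to meet bromide A2, which is flanked by an ortho benzyloxy group and the peri ring, with three free N–H groups present.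
- The cascade from A3 that sets both quaternary centres would be weak: its enantiodetermining event would be a 1,2-shift in the reversibly formed spiroindolenine A4, and the N-methyl nitrogen offers the chiral phosphate no N–H handle at any stage. One equivalent of formaldehyde would also have to ignore a free indole C3 and an electron-rich phenol, and the product could reopen under the same acid.
- The carbamate and benzyl bookkeeping on the way to A3 would be weak: acylation, benzylation, LiAlH4 reduction and hydrogenolysis would be four operations that build no bond of the skeleton.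

**Retrosynthetic overview of the new route**

- The C4a–C9a bond is shared by the piperidine, indoline and dihydrofuran rings. C4a carries the ether oxygen and the indoline aryl carbon C4b; C9a carries N9 and C4′. A Fischer [3,3] shift that lands on a fully substituted, oxygen-bearing α-carbon of a ketone creates exactly this pattern.
- Key disconnection: hexacyclic lactam ⇒ 4-aryloxy-piperidine-2,3-dione + phenylhydrazine. One operation forms C4a–C4b, N9–C9a and C9a–C4′ (interrupted Fischer indolisation ended by an aza-Friedel–Crafts arylation).
- Ring order: piperidinone (bought), aryl ether (epoxide opening by a 5-hydroxyindole), pyrroline, dihydrofuran; then Mannich reaction and reduction of C1=O to CH2.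
- The design has no biaryl coupling and no protecting group. Both quaternary centres arise together: C4a under a chiral acid, C9a as its geometric consequence. The C1 carbonyl directs enolisation, activates the ketimine, keeps N2 non-basic for the acid catalyst and ends as the C1 methylene.

Key step: step 6

**Remarks**

- Numbering: β-carboline positions carry no prime (C1, N2, C3, C4, C4a, C4b, N9, C9a); positions of the methoxyindole carry a prime.
- Assumption: the sense of induction of the chiral phosphoric acid in step 6 cannot be predicted with confidence. The acid is defined as the antipode that gives the (4aS) series.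
- Assumption: 4-bromo-2-methoxy-1-nitrobenzene, 1-methyl-5,6-dihydropyridin-2(1H)-one and phenylhydrazine are taken as catalogue compounds.

**Route**

Step 1
Reactants: 1 4-bromo-2-methoxy-1-nitrobenzene
Product: 3 5-bromo-7-methoxy-1H-indole, via nitrosoarene 2 (not isolated)
Conditions: CH2=CHMgBr (3.2 equiv), THF, −45 °C; aq. NH4Cl
Reagents that add atoms: vinylmagnesium bromide, C=C[Mg]Br
Why: Bartoli indole synthesis, for which the ortho-OMe group is the required ortho substituent; the [3,3]-shift of the N-aryl-O-vinylhydroxylamine can go only to the free ortho carbon, so Br ends at C5 and OMe at C7.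

Step 2
Reactants: 3 5-bromo-7-methoxy-1H-indole
Product: 4 7-methoxy-1H-indol-5-ol
Conditions: Pd2(dba)3 (1 mol %), tBuBrettPhos (4 mol %), KOH (3 equiv), 1,4-dioxane–H2O (1:1), 80 °C, Ar; aq. HCl to pH 6; used at once
Reagents that add atoms: potassium hydroxide, [K+].[OH-]
Why: Palladium-catalysed hydroxylation of an aryl bromide with hydroxide (C–O cross-coupling with a bulky biarylphosphine), a reaction that tolerates unprotected N–H indoles.

Step 3
Reactants: 5 1-methyl-5,6-dihydropyridin-2(1H)-one
Product: 6 3-methyl-7-oxa-3-azabicyclo[4.1.0]heptan-2-one (racemic 3,4-epoxy-1-methylpiperidin-2-one)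
Conditions: mCPBA (2.5 equiv), 2,6-di-tert-butyl-4-methylphenol (2 mol %), ClCH2CH2Cl, 75 °C
Reagents that add atoms: 3-chloroperbenzoic acid, O=C(OO)c1cccc(Cl)c1
Why: Prilezhaev epoxidation of an electron-poor conjugated alkene, which needs heat and a radical inhibitor that preserves the peracid; the lactam nitrogen is not oxidised, and the racemic epoxide suffices because its stereocentres are erased later.

Step 4
Reactants: 4 7-methoxy-1H-indol-5-ol; 6 3-methyl-7-oxa-3-azabicyclo[4.1.0]heptan-2-one
Product: 7 rac-trans-3-hydroxy-4-[(7-methoxy-1H-indol-5-yl)oxy]-1-methylpiperidin-2-one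
Conditions: Cs2CO3 (0.5 equiv), DMF, 70 °C, Ar
Reagents that add atoms: none
Why: SN2 opening of the α,β-epoxy amide by the phenoxide at C4, the β-carbon (attack next to the carbonyl is disfavoured), in the trans-diaxial sense; carbonate deprotonates the phenol but not the indole N–H, and DMF favours O-alkylation.

Step 5
Reactants: 7 rac-trans-3-hydroxy-4-[(7-methoxy-1H-indol-5-yl)oxy]-1-methylpiperidin-2-one
Product: 8 4-[(7-methoxy-1H-indol-5-yl)oxy]-1-methylpiperidine-2,3-dione (racemic, keto/enol mixture)
Conditions: Dess–Martin periodinane (1.3 equiv), NaHCO3, CH2Cl2, 0 °C; aq. Na2S2O3; used crude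
Reagents that add atoms: none
Why: Dess–Martin oxidation of the secondary α-hydroxy lactam to the 1,2-dicarbonyl compound under buffered, cold, non-acidic conditions that an N–H indole should tolerate.

Step 6
Reactants: 8 4-[(7-methoxy-1H-indol-5-yl)oxy]-1-methylpiperidine-2,3-dione; 9 phenylhydrazine
Product: 12 (4aS,9aS)-hexacyclic lactam, via hydrazone 10 (not isolated), via 3H-indole 11 (not isolated)
Conditions: 9 (1.0 equiv), 4 Å MS, toluene, 25 °C; then STRIP [6,6′-bis(2,4,6-triisopropylphenyl)-1,1′-spirobiindane-7,7′-diyl hydrogen phosphate] (10 mol %) of the handedness that delivers (4aS)-11, Amberlite CG50, toluene (0.03 M), 50 °C; then CF3CO2H (1 equiv), 25 °C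
Reagents that add atoms: none
Why: Proposed new method: condensation gives hydrazone 10, whose only possible ene-hydrazine (C3=C4, because C2 is the lactam carbonyl) is protonated by the chiral acid and undergoes the [3,3]-diaza-Cope shift of a Fischer indolisation, which forms C4a–C4b at the aryloxy-bearing carbon; rearomatisation, 5-exo-trig attack of the new aniline nitrogen on the iminium carbon and loss of NH3 (taken up by the resin, so that the acid turns over) close the pyrroline ring as 3H-indole 11. The C9a=N9 bond of 11, activated by the C1 carbonyl and by acid, is then attacked in a 5-exo-trig aza-Friedel–Crafts reaction by C4′ of the aryl ether, which closes the dihydrofuran ring. The closest known reactions are the Fischer indolisation of piperidine-2,3-dione 3-arylhydrazones to 1-oxo-tetrahydro-β-carbolines, the interrupted Fischer indolisation in which a 3H-indole is trapped by a pendant nucleophile, chiral phosphoric acid-catalysed Fischer indolisations, and the acid cyclisation of α-aryloxy ketones to benzofurans; none of them ends in a C-arylation or sets a C4a/C9a pair. C4a is set in the [3,3] step inside the hydrogen-bonded ion pair (phosphate to the hydrazine N–H bonds and the lactam C=O), and racemic 8 converges because C4 is planar in the ene-hydrazine; C9a is dictated by C4a, since the arene hangs from the oxygen on C4a and can reach only the syn face, so the 5/5 fusion is cis by construction. The step needs C4′ and not C6′ or C3′ to attack: C4′ is para to OMe and the α-position of the benzo ring, C6′ is flanked by two oxygens, and C3′ cannot reach C9a through a five-membered transition state (dilution suppresses the intermolecular path).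

Step 7
Reactants: 12 (4aS,9aS)-hexacyclic lactam
Product: 13 (4aS,9aS)-hexacyclic lactam carrying CH2NMe2 at C3′
Conditions: Me2N+=CH2 I− (1.3 equiv), MeCN–AcOH (10:1), 25 °C; aq. NaOH
Reagents that add atoms: Eschenmoser's salt (N,N-dimethylmethyleneiminium iodide), C=[N+](C)C.[I-]
Why: Mannich reaction (gramine synthesis) with a preformed iminium salt at indole C3′, the most nucleophilic carbon of 12; the lactam nitrogen is non-basic, aminomethylation of the hindered N9–H is reversible and lost on basic work-up, and the quaternary centres cannot epimerise.

Step 8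
Reactants: 13 (4aS,9aS)-hexacyclic lactam carrying CH2NMe2 at C3′
Product: 14 the target, (4aS,9aR)-configured (CNP0318114.2)
Conditions: LiAlH4 (6 equiv), THF, 0 → 55 °C; Na2SO4·10H2O
Reagents that add atoms: none
Why: LiAlH4 reduction of the tertiary lactam to the amine (C1=O to CH2); the gramine-type amine, the aryl ether, the indoline and the indole should be inert to hydride, and the descriptor at C9a changes from S to R only because C1 loses priority, not because the centre moves.

**Compound list**

1 | 4-bromo-2-methoxy-1-nitrobenzene | COc1cc(Br)ccc1[N+](=O)[O-] | starting material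
2 | 4-bromo-2-methoxy-1-nitrosobenzene (not isolated) | COc1cc(Br)ccc1N=O | intermediate
3 | 5-bromo-7-methoxy-1H-indole | COc1cc(Br)cc2cc[nH]c12 | intermediate
4 | 7-methoxy-1H-indol-5-ol | COc1cc(O)cc2cc[nH]c12 | intermediate
5 | 1-methyl-5,6-dihydropyridin-2(1H)-one | CN1CCC=CC1=O | starting material
6 | 3-methyl-7-oxa-3-azabicyclo[4.1.0]heptan-2-one (racemic, cis-fused epoxide) | CN1CCC2OC2C1=O | intermediate
7 | rac-trans-3-hydroxy-4-[(7-methoxy-1H-indol-5-yl)oxy]-1-methylpiperidin-2-one (3S*,4R*; one enantiomer drawn) | CN1CC[C@@H](Oc2cc(OC)c3[nH]ccc3c2)[C@H](O)C1=O | intermediate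
8 | 4-[(7-methoxy-1H-indol-5-yl)oxy]-1-methylpiperidine-2,3-dione (racemic) | CN1CCC(Oc2cc(OC)c3[nH]ccc3c2)C(=O)C1=O | intermediate
9 | phenylhydrazine | NNc1ccccc1 | starting material
10 | 4-[(7-methoxy-1H-indol-5-yl)oxy]-1-methyl-3-(2-phenylhydrazinylidene)piperidin-2-one (not isolated; racemic) | CN1CCC(Oc2cc(OC)c3[nH]ccc3c2)C(=NNc2ccccc2)C1=O | intermediate
11 | (4aS)-4a-[(7-methoxy-1H-indol-5-yl)oxy]-2-methyl-2,3,4,4a-tetrahydro-1H-pyrido[3,4-b]indol-1-one (3H-indole, not isolated) | CN1CC[C@]2(Oc3cc(OC)c4[nH]ccc4c3)c3ccccc3N=C2C1=O | intermediate
12 | (4aS,9aS)-hexacyclic lactam: 2-methyl-2,3,4,4a,9,9a-hexahydro-1H-β-carbolin-1-one whose C9a is bonded to C4′ and whose C4a is bonded through oxygen to C5′ of 7-methoxy-1H-indole (cis-fused benzofuro[3,2-b]indoline, N9–H and N1′–H free) | COc1cc2c(c3cc[nH]c13)[C@@]13C(=O)N(C)CC[C@]1(O2)c1ccccc1N3 | intermediate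
13 | (4aS,9aS)-lactam 12 carrying CH2NMe2 at C3′ of the methoxyindole | COc1cc2c(c3c(CN(C)C)c[nH]c13)[C@@]13C(=O)N(C)CC[C@]1(O2)c1ccccc1N3 | intermediate
14 | (4aS,9aR)-hexacyclic amine with 3′-CH2NMe2 (CNP0318114.2) | COc1cc2c(c3c(CN(C)C)c[nH]c13)[C@@]13CN(C)CC[C@]1(O2)c1ccccc1N3 | target

**Step count and risks**

Total step count: 8. Longest linear sequence: 7 steps (steps 1, 2, 4, 5, 6, 7, 8).

The three steps most likely to fail:

1. Step 6 (Proposed new method). The conjugated hydrazone may tautomerise too slowly to the ene-hydrazine under the weak chiral acid, the phosphate may discriminate the faces of the [3,3] shift poorly, or the hydrazone may lose aryloxide. The fallback uses known chemistry, sets out from 8 and comes back at 12. Ketone 8 and phenylhydrazine 9 would be heated in acetic acid at 80 °C, a classical Fischer indolisation at a fully substituted α-carbon that runs through hydrazone 10, to give the racemic 3H-indole F1. F1 would be closed with CF3CO2H in CH2Cl2 (arylation of an activated ketimine) to the racemic cis-fused lactam F2. F2 would be resolved by preparative chromatography on a chiral stationary phase, which returns (4aS,9aS)-12 and leaves the mirror-image lactam F3.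

2. Step 5. The periodinane may oxidise the electron-rich indole ring, or the enolisable α-aryloxy dione may decompose on isolation. The fallback puts the oxidation before the indole is attached; it sets out from epoxide 6 and comes back at hydrazone 10. Epoxide 6 would be opened with LiBr and AcOH in THF to rac-trans-4-bromo-3-hydroxy-1-methylpiperidin-2-one F4, and F4 would be oxidised with Dess–Martin periodinane to 4-bromo-1-methylpiperidine-2,3-dione F5. F5 would be condensed with 9 in cold AcOH to the α-bromo hydrazone F6. Na2CO3 in CH2Cl2 would eliminate HBr from F6 to the azoalkene 1-methyl-3-(phenyldiazenyl)-5,6-dihydropyridin-2(1H)-one F7, to which phenol 4 would add through oxygen at C4 to give 10. Compound 10 would enter step 6 at the acid stage.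

3. Step 8. The hindered lactam may be reduced incompletely, or hydride may induce loss of dimethylamine from the gramine unit at the temperature that the reduction needs. The fallback reverses the order of the last two operations; it sets out from 12 and comes back at 14. Lactam 12 would be reduced with LiAlH4 in THF to the (4aS,9aR)-hexacyclic amine without the aminomethyl group F8, and F8 would be treated with Eschenmoser's salt in MeCN–AcOH to give 14.

**Further compounds**

F1 | step 6 | racemic 4a-[(7-methoxy-1H-indol-5-yl)oxy]-2-methyl-2,3,4,4a-tetrahydro-1H-pyrido[3,4-b]indol-1-one | CN1CCC2(Oc3cc(OC)c4[nH]ccc4c3)c3ccccc3N=C2C1=O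
F2 | step 6 | racemic cis-fused hexacyclic lactam (4aS*,9aS*), racemate of 12 | COc1cc2c(c3cc[nH]c13)C13C(=O)N(C)CCC1(O2)c1ccccc1N3
F3 | step 6 | (4aR,9aR)-hexacyclic lactam, mirror image of 12 | COc1cc2c(c3cc[nH]c13)[C@]13C(=O)N(C)CC[C@@]1(O2)c1ccccc1N3
F4 | step 5 | rac-trans-4-bromo-3-hydroxy-1-methylpiperidin-2-one (one enantiomer drawn) | CN1CC[C@@H](Br)[C@H](O)C1=O
F5 | step 5 | 4-bromo-1-methylpiperidine-2,3-dione (racemic) | CN1CCC(Br)C(=O)C1=O
F6 | step 5 | 4-bromo-1-methyl-3-(2-phenylhydrazinylidene)piperidin-2-one (racemic) | CN1CCC(Br)C(=NNc2ccccc2)C1=O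
F7 | step 5 | 1-methyl-3-[(E)-phenyldiazenyl]-5,6-dihydropyridin-2(1H)-one | CN1CCC=C(/N=N/c2ccccc2)C1=O
F8 | step 8 | (4aS,9aR)-hexacyclic amine without the 3′-aminomethyl group | COc1cc2c(c3cc[nH]c13)[C@@]13CN(C)CC[C@]1(O2)c1ccccc1N3
A1 | direct plan | methyl N-{2-[2-(4,4,5,5-tetramethyl-1,3,2-dioxaborolan-2-yl)-1H-indol-3-yl]ethyl}carbamate | COC(=O)NCCc1c(B2OC(C)(C)C(C)(C)O2)[nH]c2ccccc12
A2 | direct plan | 5-(benzyloxy)-4-bromo-7-methoxy-1H-indole | COc1cc(OCc2ccccc2)c(Br)c2cc[nH]c12
A3 | direct plan | 7-methoxy-4-{3-[2-(methylamino)ethyl]-1H-indol-2-yl}-1H-indol-5-ol | CNCCc1c(-c2c(O)cc(OC)c3[nH]ccc23)[nH]c2ccccc12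
A4 | direct plan | 7-methoxy-4-(1′-methylspiro[indole-3,3′-pyrrolidin]-2-yl)-1H-indol-5-ol (spiro centre not defined) | CN1CCC2(C1)C(-c1c(O)cc(OC)c3[nH]ccc13)=Nc1ccccc12
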